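**Plan**
1. Ring A is the 1,3,5-trisubstituted ring, ring B the ring with two hydroxyls; the bridge is numbered C1 (on ring B) to C16 (on ring A). Retrosynthetic cuts, in order: the three O-methyl masks; the C7–C8 bond of the bridge (opening the ring to a diacid, activated as a bis(N-acyloxyphthalimide)); the C1–C2 bond next to ring B (Wittig alkene); the aryl–O bond at ring B (Ullmann); the aryl–C16 bond at ring A (B-alkyl Suzuki).
2. Forward: ring A receives its C10 acid chain, the diaryl ether is made, ring B receives its C8 acid chain, and the 22-membered ring is closed last by a nickel-electrocatalytic doubly decarboxylative CH2–CH2 coupling; demethylation ends the route.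
3. Enabling feature: the bridge is a bare (CH2)16 chain, C7 and C8 are primary carbons six and eight methylenes away from rings B and A, and the ether oxygen between ring A and ring B already ties both chain ends into one molecule. A traceless union of two primary radicals (only CO2 and phthalimide leave) therefore gives the ring at its final oxidation level.
4. Stereochemistry: the target has no stereocentre; the only stereo-element on the way, the Wittig alkene geometry, is erased by hydrogenation.

Key step: step 7

Remark: compounds 1, 2, 5 and 7 are taken to be purchasable.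

**Step 1**
Reactants: 1 3-bromo-5-methoxyphenol; 2 methyl dec-9-enoate
Product: 4 methyl 10-(3-hydroxy-5-methoxyphenyl)decanoate, via alkylborane 3 (not isolated)
Conditions: 2, 9-BBN, THF, 0 °C to rt; then 1, Pd(dppf)Cl2 (5 mol%), aq. K3PO4 (3 equiv), DMF, 60 °C
Reagents that add atoms: none
Why: B-alkyl Suzuki–Miyaura coupling, in which anti-Markovnikov hydroboration of the terminal alkene gives the primary alkylborane, which transmetalates to the arylpalladium bromide from 1, and the wide-bite-angle dppf ligand makes reductive elimination faster than β-hydride elimination while ester and free phenol are tolerated.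

**Step 2**
Reactants: 4 methyl 10-(3-hydroxy-5-methoxyphenyl)decanoate; 5 2-bromo-3,5-dimethoxybenzaldehyde
Product: 6 methyl 10-[3-(2-formyl-4,6-dimethoxyphenoxy)-5-methoxyphenyl]decanoate
Conditions: CuI (10 mol%), picolinic acid (20 mol%), K3PO4 (2 equiv), DMSO, 90 °C
Reagents that add atoms: none
Why: Ullmann-type copper-catalysed diaryl ether synthesis, in which the ortho-formyl group of 5 assists activation of the C–Br bond at copper, the unhindered 3,5-disubstituted phenoxide of 4 is a good nucleophile, and the picolinic acid ligand suits ortho-flanked aryl halides.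

**Step 3**
Reactants: 6 methyl 10-[3-(2-formyl-4,6-dimethoxyphenoxy)-5-methoxyphenyl]decanoate; 7 (6-carboxyhexyl)triphenylphosphonium bromide
Product: 9 (Z)-8-{2-[3-methoxy-5-(10-methoxy-10-oxodecyl)phenoxy]-3,5-dimethoxyphenyl}oct-7-enoic acid, via carboxylate ylide 8 (not isolated)
Conditions: 7 (1.5 equiv), NaN(SiMe3)2 (3.0 equiv), THF, 0 °C; then 6, −78 °C to rt; aq. HCl work-up
Reagents that add atoms: none
Why: Wittig olefination with a non-stabilised ylide, which adds to the aryl aldehyde far faster than to the remote methyl ester at low temperature; the Z alkene should predominate, but the geometry is irrelevant because step 4 saturates it.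

**Step 4**
Reactants: 9 (Z)-8-{2-[3-methoxy-5-(10-methoxy-10-oxodecyl)phenoxy]-3,5-dimethoxyphenyl}oct-7-enoic acid
Product: 10 8-{2-[3-methoxy-5-(10-methoxy-10-oxodecyl)phenoxy]-3,5-dimethoxyphenyl}octanoic acid
Conditions: H2 (1 atm), Pd/C (10 wt%), EtOAc, rt
Reagents that add atoms: none
Why: Heterogeneous catalytic hydrogenation of a disubstituted styrene-type alkene, to which the aryl methyl ethers, the diaryl ether, the ester and the acid are inert.

**Step 5**
Reactants: 10 8-{2-[3-methoxy-5-(10-methoxy-10-oxodecyl)phenoxy]-3,5-dimethoxyphenyl}octanoic acid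
Product: 11 10-{3-[2-(7-carboxyheptyl)-4,6-dimethoxyphenoxy]-5-methoxyphenyl}decanoic acid
Conditions: LiOH·H2O (5 equiv), THF/MeOH/H2O, rt; then 1 M HCl
Reagents that add atoms: lithium hydroxide, [Li+].[OH-]
Why: Ester saponification by acyl addition–elimination of hydroxide, with no other base-labile group present in 10.

**Step 6**
Reactants: 11 10-{3-[2-(7-carboxyheptyl)-4,6-dimethoxyphenoxy]-5-methoxyphenyl}decanoic acid
Product: 12 bis(N-hydroxyphthalimide) ester of 11: 1,3-dioxoisoindolin-2-yl 10-{3-[2-(8-[(1,3-dioxoisoindolin-2-yl)oxy]-8-oxooctyl)-4,6-dimethoxyphenoxy]-5-methoxyphenyl}decanoate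
Conditions: N-hydroxyphthalimide (2.4 equiv), DIC (2.4 equiv), DMAP (10 mol%), CH2Cl2, rt
Reagents that add atoms: N-hydroxyphthalimide, ON1C(=O)c2ccccc2C1=O
Why: Carbodiimide (Steglich-type) esterification of both primary carboxylic acids, which installs the two redox-active esters without touching the aryl ethers.

**Step 7**
Reactants: 12 bis(N-hydroxyphthalimide) ester of 11
Product: 13 tri-O-methylgrevirobstol B (the 22-membered macrocycle with all three phenols as methyl ethers)
Conditions: NiCl2·6H2O (0.3 equiv), 2,2':6',2''-terpyridine (0.3 equiv), AgNO3 (0.3 equiv), LiBr (electrolyte), NMP, Mg anode, RVC cathode, undivided cell, constant current, rt; 12 added by syringe pump over 12 h (end concentration about 2 mM)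
Reagents that add atoms: none
Why: Proposed new method: an intramolecular, ring-closing version of the nickel-electrocatalytic doubly decarboxylative C(sp3)–C(sp3) coupling of redox-active esters; the closest known reaction type is the intermolecular nickel-catalysed reductive homo- or cross-coupling of two primary alkyl N-hydroxyphthalimide esters or alkyl halides. Single-electron reduction of one N-acyloxyphthalimide by low-valent nickel (or at the silver-coated cathode) gives, after loss of CO2 and phthalimide anion, a primary alkyl radical that is captured by nickel; the alkylnickel species is reduced at the cathode, activates the second redox-active ester of the same molecule in the same way, and the resulting dialkylnickel intermediate forms the C7–C8 bond by reductive elimination. The 22-membered ring is closed end to end through a 23-membered dialkylnickel chelate, that is by C–C reductive elimination and not by attack on a π bond, so no exo/endo constraint applies, and no stereocentre is formed. The selectivity needed is ring closure over intermolecular coupling and over hydrodecarboxylation or β-hydride elimination of the alkylnickel species; it is secured by slow addition of 12 (sub-millimolar stationary concentration), by the bent 1,2/1,3-linked diaryl ether hinge that starts both chains in roughly the same direction, and by the tridentate terpyridine ligand, which disfavours β-hydride elimination. Both radical precursors are primary, unhindered and electronically alike, so the order of activation does not matter and no cross-selectivity problem arises; the electron-rich arenes, which would be oxidised under an anodic Kolbe coupling of diacid 11, are inert under these cathodic conditions.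

**Step 8**
Reactants: 13 tri-O-methylgrevirobstol B
Product: 14 grevirobstol B
Conditions: BBr3 (6 equiv), CH2Cl2, −78 °C to rt; then MeOH, H2O
Reagents that add atoms: none
Why: Lewis-acid cleavage of aryl methyl ethers with BBr3 (bromide attacks the O-methyl carbon of the boron-coordinated ether), a process that cannot cleave the diaryl ether and leaves the saturated bridge untouched.

**Compound list**
1 | 3-bromo-5-methoxyphenol | COc1cc(O)cc(Br)c1 | starting material
2 | methyl dec-9-enoate | C=CCCCCCCCC(=O)OC | starting material
3 | methyl 10-(9-borabicyclo[3.3.1]nonan-9-yl)decanoate (alkylborane formed in the flask) | COC(=O)CCCCCCCCCB1C2CCCC1CCC2 | intermediate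
4 | methyl 10-(3-hydroxy-5-methoxyphenyl)decanoate | COC(=O)CCCCCCCCCc1cc(O)cc(OC)c1 | intermediate
5 | 2-bromo-3,5-dimethoxybenzaldehyde | COc1cc(OC)c(Br)c(C=O)c1 | starting material
6 | methyl 10-[3-(2-formyl-4,6-dimethoxyphenoxy)-5-methoxyphenyl]decanoate | COC(=O)CCCCCCCCCc1cc(OC)cc(Oc2c(C=O)cc(OC)cc2OC)c1 | intermediate
7 | (6-carboxyhexyl)triphenylphosphonium bromide | OC(=O)CCCCCC[P+](c1ccccc1)(c1ccccc1)c1ccccc1.[Br-] | starting material
8 | sodium 7-(triphenyl-λ5-phosphanylidene)heptanoate (carboxylate ylide formed in the flask) | [Na+].[O-]C(=O)CCCCCC=P(c1ccccc1)(c1ccccc1)c1ccccc1 | intermediate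
9 | (Z)-8-{2-[3-methoxy-5-(10-methoxy-10-oxodecyl)phenoxy]-3,5-dimethoxyphenyl}oct-7-enoic acid (any E isomer converges in step 4) | COC(=O)CCCCCCCCCc1cc(OC)cc(Oc2c(/C=C\CCCCCC(=O)O)cc(OC)cc2OC)c1 | intermediate
10 | 8-{2-[3-methoxy-5-(10-methoxy-10-oxodecyl)phenoxy]-3,5-dimethoxyphenyl}octanoic acid | COC(=O)CCCCCCCCCc1cc(OC)cc(Oc2c(CCCCCCCC(=O)O)cc(OC)cc2OC)c1 | intermediate
11 | 10-{3-[2-(7-carboxyheptyl)-4,6-dimethoxyphenoxy]-5-methoxyphenyl}decanoic acid | OC(=O)CCCCCCCCCc1cc(OC)cc(Oc2c(CCCCCCCC(=O)O)cc(OC)cc2OC)c1 | intermediate
12 | bis(N-hydroxyphthalimide) ester of 11 | O=C(CCCCCCCCCc1cc(OC)cc(Oc2c(CCCCCCCC(=O)ON3C(=O)c4ccccc4C3=O)cc(OC)cc2OC)c1)ON1C(=O)c2ccccc2C1=O | intermediate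
13 | tri-O-methylgrevirobstol B (22-membered macrocycle; ring A carries one methoxy group, ring B two) | COc1cc2cc(c1)Oc1c(OC)cc(OC)cc1CCCCCCCCCCCCCCCC2 | intermediate
14 | grevirobstol B | Oc1cc2cc(c1)Oc1c(O)cc(O)cc1CCCCCCCCCCCCCCCC2 | target

**Totals**
Total step count: 8. Longest linear sequence: 8 steps (from 1 and 2 to 14).

**Steps most likely to fail**

Step 7 (proposed new method). The macrocyclic ring closure through the nickel chelate may be outrun by intermolecular coupling to dimers and oligomers, or by reduction or β-hydride elimination of the chain ends. The fallback is ring-closing olefin metathesis, which forms the same C7–C8 bond by known chemistry. It sets out from diacid 11. BH3·THF reduces both acids to the diol 10-{3-[2-(8-hydroxyoctyl)-4,6-dimethoxyphenoxy]-5-methoxyphenyl}decan-1-ol F1. CBr4/PPh3 in CH2Cl2 converts it into the dibromide 1-(8-bromooctyl)-2-[3-(10-bromodecyl)-5-methoxyphenoxy]-3,5-dimethoxybenzene F2. KOtBu in THF eliminates both primary bromides to the diene 2-[3-(dec-9-en-1-yl)-5-methoxyphenoxy]-3,5-dimethoxy-1-(oct-7-en-1-yl)benzene F3. The second-generation Grubbs catalyst RuCl2(=CHPh)(H2IMes)(PCy3) in refluxing CH2Cl2 at about 1 mM should close the ring to the cycloalkene 7,8-didehydro-tri-O-methylgrevirobstol B F4 (E/Z mixture) with loss of ethene. Hydrogenation over Pd/C in EtOAc saturates the alkene and returns to the route at 13.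

Step 2. Activation of the C–Br bond, which is flanked by formyl and methoxy groups and deactivated by the para-methoxy group, may be slow, so that reductive debromination of 5 or base-induced degradation of the aldehyde takes over at the temperature needed. The fallback is a metal-free nucleophilic aromatic substitution and sets out from phenol 4. Its partner, 2-fluoro-3,5-dimethoxybenzaldehyde F5, should form from purchasable 3,5-dimethoxybenzaldehyde with Selectfluor in MeCN, at the same ring position that bromination attacks. Heating 4 and this fluoride with K2CO3 in DMA at 120–140 °C should give the ether by addition–elimination, the ortho-formyl group stabilising the Meisenheimer adduct. The fallback comes back to the route at 6.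

Step 1. Oxidative addition to the electron-rich bromophenoxide may be sluggish, so that protodeboronation of the alkylborane and partial hydrolysis of the methyl ester by the aqueous base compete. The fallback replaces the sp3–sp2 coupling by an alkyne coupling followed by saturation and sets out from 1. Sonogashira coupling of 1 with purchasable methyl dec-9-ynoate (Pd(PPh3)2Cl2, CuI, Et3N, DMF, 70 °C) needs neither an alkylborane nor aqueous base and leaves the phenol un-ionised. It should give methyl 10-(3-hydroxy-5-methoxyphenyl)dec-9-ynoate F6. Hydrogenation over Pd/C in EtOAc then returns to the route at 4.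

**Further compounds**
F1 | step 7 | 10-{3-[2-(8-hydroxyoctyl)-4,6-dimethoxyphenoxy]-5-methoxyphenyl}decan-1-ol | OCCCCCCCCCCc1cc(OC)cc(Oc2c(CCCCCCCCO)cc(OC)cc2OC)c1
F2 | step 7 | 1-(8-bromooctyl)-2-[3-(10-bromodecyl)-5-methoxyphenoxy]-3,5-dimethoxybenzene | BrCCCCCCCCCCc1cc(OC)cc(Oc2c(CCCCCCCCBr)cc(OC)cc2OC)c1
F3 | step 7 | 2-[3-(dec-9-en-1-yl)-5-methoxyphenoxy]-3,5-dimethoxy-1-(oct-7-en-1-yl)benzene | C=CCCCCCCCCc1cc(OC)cc(Oc2c(CCCCCCC=C)cc(OC)cc2OC)c1
F4 | step 7 | 7,8-didehydro-tri-O-methylgrevirobstol B (E/Z mixture, geometry left open) | COc1cc2cc(c1)Oc1c(OC)cc(OC)cc1CCCCCCC=CCCCCCCCC2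
F5 | step 2 | 2-fluoro-3,5-dimethoxybenzaldehyde | COc1cc(OC)c(F)c(C=O)c1
F6 | step 1 | methyl 10-(3-hydroxy-5-methoxyphenyl)dec-9-ynoate | COC(=O)CCCCCCCC#Cc1cc(O)cc(OC)c1
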